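Each depside bond is disconnected between the ester oxygen and C4 of the phenolic ring. In rings A and B that carbon lies between the C3 and C5 hydroxyls, exactly as C2 lies between the carbonyls of a 5-carboxycyclohexane-1,3-dione, so both rings are carried as one 2-diazo-1,3-dione. In the key step its rhodium carbenoid inserts into the carboxylic O–H of the perbenzylated B–C acid, forging the C4–O bond of future ring A with the para regiochemistry built in; non-basic dehydrogenation then unveils both flanking phenols. The precursors are tert-butyl 4-diazo-3,5-dioxocyclohexane-1-carboxylate and 3,5-bis(benzyloxy)-4-[3,4,5-tris(benzyloxy)benzoyloxy]benzoic acid.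

Key step: step 8

Remark: compounds 6 and 10 are drawn as diketo tautomers but should rest as 3-hydroxy-enones, so their ring sp3 carbons carry no lasting stereochemistry; the target has no stereocentre.

Step 1
Reactants: 1 3,5-dihydroxybenzoic acid
Product: 2 tert-butyl 3,5-dihydroxybenzoate
Conditions: Me2NCH(OtBu)2 (3 equiv), toluene, 80 °C
Reagents that add atoms: N,N-dimethylformamide di-tert-butyl acetal, CN(C)C(OC(C)(C)C)OC(C)(C)C
Why: tert-butyl esterification with a formamide acetal, in which only the carboxylic acid is acidic enough to activate the acetal and accept the tert-butyl group, so the two phenols should stay free.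

Step 2
Reactants: 2 tert-butyl 3,5-dihydroxybenzoate
Product: 3 tert-butyl 3,5-dioxocyclohexane-1-carboxylate
Conditions: H2 (4 atm), Rh/Al2O3 (5 wt % Rh), NaOH (1.05 equiv), H2O–EtOH, rt; then cold 1 M HCl to pH 3
Reagents that add atoms: none
Why: partial catalytic hydrogenation of a resorcinol monoanion, which should stop at the 1,3-dione because the product is held as its enolate and resists further reduction; the tert-butyl ester tolerates one equivalent of aqueous base at room temperature.

Step 3
Reactants: 3 tert-butyl 3,5-dioxocyclohexane-1-carboxylate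
Product: 4 tert-butyl 4-diazo-3,5-dioxocyclohexane-1-carboxylate
Conditions: 4-acetamidobenzenesulfonyl azide (1.1 equiv), Et3N (1.2 equiv), MeCN, 0 °C to rt
Reagents that add atoms: 4-acetamidobenzenesulfonyl azide, CC(=O)Nc1ccc(cc1)S(=O)(=O)N=[N+]=[N-]
Why: Regitz diazo transfer to the doubly activated methylene, in which the enolate adds to the terminal azide nitrogen and the adduct collapses to the diazodione and the sulfonamide.

Step 4
Reactants: 4 tert-butyl 4-diazo-3,5-dioxocyclohexane-1-carboxylate; 5 3,4,5-tris(benzyloxy)benzoic acid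
Product: 6 tert-butyl 3,5-dioxo-4-[3,4,5-tris(benzyloxy)benzoyloxy]cyclohexane-1-carboxylate
Conditions: Rh2(OAc)4 (2 mol %), ClCH2CH2Cl, 70 °C; 4 (1.2 equiv) added by syringe pump to 5 and the catalyst
Reagents that add atoms: none
Why: rhodium-carbenoid O–H insertion, in which Rh2(OAc)4 releases N2 from the diazodione and the electrophilic carbene carbon is captured by the carboxylic oxygen followed by proton transfer; slow addition keeps the diazo concentration low so that insertion should outrun carbene dimerisation.

Step 5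
Reactants: 6 tert-butyl 3,5-dioxo-4-[3,4,5-tris(benzyloxy)benzoyloxy]cyclohexane-1-carboxylate
Product: 7 tert-butyl 3,5-dihydroxy-4-[3,4,5-tris(benzyloxy)benzoyloxy]benzoate
Conditions: I2 (20 mol %), DMSO, 80 °C, N2
Reagents that add atoms: none
Why: iodine-catalysed oxidative aromatisation of a cyclohexane-1,3-dione with DMSO as terminal oxidant (α-iodination beside the ketone, loss of HI toward the ester-bearing carbon, tautomerisation), run without base so that the aroyl group should stay on O4.

Step 6
Reactants: 7 tert-butyl 3,5-dihydroxy-4-[3,4,5-tris(benzyloxy)benzoyloxy]benzoate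
Product: 8 tert-butyl 3,5-bis(benzyloxy)-4-[3,4,5-tris(benzyloxy)benzoyloxy]benzoate
Conditions: BnOC(=NH)CCl3 (3 equiv), TfOH (5 mol %), CH2Cl2, 0 °C to rt
Reagents that add atoms: benzyl 2,2,2-trichloroacetimidate, N=C(OCc1ccccc1)C(Cl)(Cl)Cl
Why: acid-catalysed O-benzylation with a trichloroacetimidate donor, which never generates a phenoxide and so should suppress the base-induced shift of the aroyl group to a neighbouring oxygen, while catalytic TfOH at 0 °C is tolerated by a tert-butyl ester.

Step 7
Reactants: 8 tert-butyl 3,5-bis(benzyloxy)-4-[3,4,5-tris(benzyloxy)benzoyloxy]benzoate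
Product: 9 3,5-bis(benzyloxy)-4-[3,4,5-tris(benzyloxy)benzoyloxy]benzoic acid
Conditions: TFA–CH2Cl2 (1:4), 0 °C to rt
Reagents that add atoms: none
Why: acidolysis of the tert-butyl ester by loss of isobutene (E1), conditions under which aryl benzyl ethers and the aryl ester should survive a short exposure.

Step 8
Reactants: 4 tert-butyl 4-diazo-3,5-dioxocyclohexane-1-carboxylate; 9 3,5-bis(benzyloxy)-4-[3,4,5-tris(benzyloxy)benzoyloxy]benzoic acid
Product: 10 tert-butyl 4-{3,5-bis(benzyloxy)-4-[3,4,5-tris(benzyloxy)benzoyloxy]benzoyloxy}-3,5-dioxocyclohexane-1-carboxylate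
Conditions: Rh2(OAc)4 (2 mol %), ClCH2CH2Cl, 70 °C; 4 (1.2 equiv) added by syringe pump to 9 and the catalyst
Reagents that add atoms: none
Why: Rh2(OAc)4 strips N2 from 4 to give an electrophilic acceptor/acceptor rhodium carbenoid, the carboxyl oxygen of 9 adds to the carbene carbon, and a proton shift in the resulting oxonium ylide releases the catalyst and the 2-acyloxy-1,3-dione, which settles as its enol. The closest known reaction type is the divalent-rhodium-catalysed O–H insertion of 2-diazo-1,3-dicarbonyl compounds into carboxylic acids, the same operation as step 4. No ring is closed: only the bond between C4 of the future ring A and the ester oxygen is formed, and the six-membered carbocycle is aromatised in step 9. No lasting stereocentre is created, because C4 becomes sp2 on enolisation. The step needs chemoselectivity for the single carboxylic O–H over Wolff ring contraction, carbene dimerisation and attack on benzyl ether oxygens or arenes; this is secured by the absence of any other O–H in 9, by slow addition of 4 to acid and catalyst, and by the lack of a C–H next to the carbene carbon that could shift. The site of the new C–O bond is fixed, since the carbene carbon is the one between the two carbonyls, which become the C3 and C5 hydroxyls of ring A.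

Step 9
Reactants: 10 tert-butyl 4-{3,5-bis(benzyloxy)-4-[3,4,5-tris(benzyloxy)benzoyloxy]benzoyloxy}-3,5-dioxocyclohexane-1-carboxylate
Product: 11 tert-butyl 4-{3,5-bis(benzyloxy)-4-[3,4,5-tris(benzyloxy)benzoyloxy]benzoyloxy}-3,5-dihydroxybenzoate
Conditions: I2 (20 mol %), DMSO, 80 °C, N2
Reagents that add atoms: none
Why: the same iodine-catalysed oxidative aromatisation of a cyclohexane-1,3-dione as in step 5, which should convert the two ketones into the free C3 and C5 phenols of ring A without base, so neither depside ester should migrate.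

Step 10
Reactants: 11 tert-butyl 4-{3,5-bis(benzyloxy)-4-[3,4,5-tris(benzyloxy)benzoyloxy]benzoyloxy}-3,5-dihydroxybenzoate
Product: 13 4-[3,5-dihydroxy-4-(3,4,5-trihydroxybenzoyloxy)benzoyloxy]-3,5-dihydroxybenzoic acid (target CNP0121783.0), via pentabenzyl tridepside acid 12 (not isolated)
Conditions: TFA–CH2Cl2 (1:4), 0 °C to rt; evaporate; then H2 (1 atm), Pd/C (10 wt % Pd), THF, rt
Reagents that add atoms: none
Why: acidolysis of the tert-butyl ester followed by hydrogenolysis of the five benzyl ethers in a neutral, non-nucleophilic solvent, so that neither acyl shift nor solvolysis of the two depside esters should occur and the product is obtained by filtration and evaporation.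

Compound list
1 | 3,5-dihydroxybenzoic acid | O=C(O)c1cc(O)cc(O)c1 | starting material
2 | tert-butyl 3,5-dihydroxybenzoate | CC(C)(C)OC(=O)c1cc(O)cc(O)c1 | intermediate
3 | tert-butyl 3,5-dioxocyclohexane-1-carboxylate | CC(C)(C)OC(=O)C1CC(=O)CC(=O)C1 | intermediate
4 | tert-butyl 4-diazo-3,5-dioxocyclohexane-1-carboxylate | CC(C)(C)OC(=O)C1CC(=O)C(=[N+]=[N-])C(=O)C1 | intermediate
5 | 3,4,5-tris(benzyloxy)benzoic acid | O=C(O)c1cc(OCc2ccccc2)c(OCc2ccccc2)c(OCc2ccccc2)c1 | starting material
6 | tert-butyl 3,5-dioxo-4-[3,4,5-tris(benzyloxy)benzoyloxy]cyclohexane-1-carboxylate (diketo tautomer drawn) | CC(C)(C)OC(=O)C1CC(=O)C(OC(=O)c2cc(OCc3ccccc3)c(OCc3ccccc3)c(OCc3ccccc3)c2)C(=O)C1 | intermediate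
7 | tert-butyl 3,5-dihydroxy-4-[3,4,5-tris(benzyloxy)benzoyloxy]benzoate | CC(C)(C)OC(=O)c1cc(O)c(OC(=O)c2cc(OCc3ccccc3)c(OCc3ccccc3)c(OCc3ccccc3)c2)c(O)c1 | intermediate
8 | tert-butyl 3,5-bis(benzyloxy)-4-[3,4,5-tris(benzyloxy)benzoyloxy]benzoate | CC(C)(C)OC(=O)c1cc(OCc2ccccc2)c(OC(=O)c2cc(OCc3ccccc3)c(OCc3ccccc3)c(OCc3ccccc3)c2)c(OCc2ccccc2)c1 | intermediate
9 | 3,5-bis(benzyloxy)-4-[3,4,5-tris(benzyloxy)benzoyloxy]benzoic acid | O=C(O)c1cc(OCc2ccccc2)c(OC(=O)c2cc(OCc3ccccc3)c(OCc3ccccc3)c(OCc3ccccc3)c2)c(OCc2ccccc2)c1 | intermediate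
10 | tert-butyl 4-{3,5-bis(benzyloxy)-4-[3,4,5-tris(benzyloxy)benzoyloxy]benzoyloxy}-3,5-dioxocyclohexane-1-carboxylate (diketo tautomer drawn) | CC(C)(C)OC(=O)C1CC(=O)C(OC(=O)c2cc(OCc3ccccc3)c(OC(=O)c3cc(OCc4ccccc4)c(OCc4ccccc4)c(OCc4ccccc4)c3)c(OCc3ccccc3)c2)C(=O)C1 | intermediate
11 | tert-butyl 4-{3,5-bis(benzyloxy)-4-[3,4,5-tris(benzyloxy)benzoyloxy]benzoyloxy}-3,5-dihydroxybenzoate | CC(C)(C)OC(=O)c1cc(O)c(OC(=O)c2cc(OCc3ccccc3)c(OC(=O)c3cc(OCc4ccccc4)c(OCc4ccccc4)c(OCc4ccccc4)c3)c(OCc3ccccc3)c2)c(O)c1 | intermediate
12 | 4-{3,5-bis(benzyloxy)-4-[3,4,5-tris(benzyloxy)benzoyloxy]benzoyloxy}-3,5-dihydroxybenzoic acid (pentabenzyl tridepside acid) | O=C(O)c1cc(O)c(OC(=O)c2cc(OCc3ccccc3)c(OC(=O)c3cc(OCc4ccccc4)c(OCc4ccccc4)c(OCc4ccccc4)c3)c(OCc3ccccc3)c2)c(O)c1 | intermediate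
13 | 4-[3,5-dihydroxy-4-(3,4,5-trihydroxybenzoyloxy)benzoyloxy]-3,5-dihydroxybenzoic acid | O=C(O)c1cc(O)c(OC(=O)c2cc(O)c(OC(=O)c3cc(O)c(O)c(O)c3)c(O)c2)c(O)c1 | target

Total step count: 10. Longest linear sequence: 10 steps (1 to 13; compound 4 from steps 1–3 serves both insertions, and 5 is bought).

Steps most likely to fail

Step 8 (key insertion). The carbenoid may be used up by Wolff ring contraction, by dimerisation, by attack on benzyl ether oxygens or benzyl rings, or by a second insertion into the enol O–H of the product before the bulky acid captures it. The fallback replaces the carbene by a trivalent-iodine leaving group on the same carbon. It sets out from dione 3: PhI(OAc)2 with KOH in MeOH at 0 °C should give the iodonium ylide tert-butyl 3,5-dioxo-4-(phenyl-λ3-iodanylidene)cyclohexane-1-carboxylate F1. Warming F1 with acid 9 in CH2Cl2 without any metal should protonate the ylide carbon and couple the carboxylate to it with loss of iodobenzene, which comes back to the route at compound 10. The same change would serve step 4 (F1 with acid 5 gives 6).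

Step 5 (the same operation recurs in step 9). Acid formed in the iodine cycle may strip the tert-butyl group, iodine may substitute the electron-rich product ring, or the aroyl group may shift to one of the two free neighbouring hydroxyls at 80 °C. The fallback caps the enol before the oxidation, so that an ordinary cyclohexenone is dehydrogenated without halogen and only one phenol is ever free. It sets out from compound 6: benzyl trichloroacetimidate in CH2Cl2 (the acidic enol promotes its own O-alkylation) should give the vinylogous ester tert-butyl 3-(benzyloxy)-5-oxo-4-[3,4,5-tris(benzyloxy)benzoyloxy]cyclohex-3-ene-1-carboxylate F2. Aerobic dehydrogenation with divalent palladium (Pd(OCOCF3)2, 2-(dimethylamino)pyridine, O2, DMSO, 80 °C) should then give tert-butyl 3-(benzyloxy)-5-hydroxy-4-[3,4,5-tris(benzyloxy)benzoyloxy]benzoate F3. Benzylation of its single phenol under the conditions of step 6 comes back to the route at compound 8.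

Step 6 (benzylation). Under the acid catalyst the tert-butyl group may be lost, the ring may be C-benzylated, or the aroyl group may move from O4 to O3 before both hydroxyls are capped. The fallback builds ring B with its benzyl ethers already in place and forms the ester by acylating a phenol that has no free neighbouring hydroxyl. It sets out from acid 5 and from 3,4,5-trihydroxybenzoic acid F4 (gallic acid, bought). F4 with DMF di-tert-butyl acetal should give tert-butyl 3,4,5-trihydroxybenzoate F5. Allyl bromide and KHCO3 in DMF should alkylate only the most acidic 4-hydroxyl to give tert-butyl 4-(allyloxy)-3,5-dihydroxybenzoate F6. BnBr and K2CO3 should give tert-butyl 4-(allyloxy)-3,5-bis(benzyloxy)benzoate F7, and Pd(PPh3)4 with morpholine should remove the allyl group to give tert-butyl 3,5-bis(benzyloxy)-4-hydroxybenzoate F8. Carbodiimide coupling of F8 with acid 5 (EDC·HCl, DMAP, CH2Cl2) comes back to the route at compound 8, bypassing steps 4 to 6.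

Further compounds
F1 | step 8 | tert-butyl 3,5-dioxo-4-(phenyl-λ3-iodanylidene)cyclohexane-1-carboxylate | CC(C)(C)OC(=O)C1CC(=O)C([I+]c2ccccc2)=C([O-])C1
F2 | step 5 | tert-butyl 3-(benzyloxy)-5-oxo-4-[3,4,5-tris(benzyloxy)benzoyloxy]cyclohex-3-ene-1-carboxylate (racemic) | CC(C)(C)OC(=O)C1CC(=O)C(OC(=O)c2cc(OCc3ccccc3)c(OCc3ccccc3)c(OCc3ccccc3)c2)=C(OCc2ccccc2)C1
F3 | step 5 | tert-butyl 3-(benzyloxy)-5-hydroxy-4-[3,4,5-tris(benzyloxy)benzoyloxy]benzoate | CC(C)(C)OC(=O)c1cc(O)c(OC(=O)c2cc(OCc3ccccc3)c(OCc3ccccc3)c(OCc3ccccc3)c2)c(OCc2ccccc2)c1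
F4 | step 6 | 3,4,5-trihydroxybenzoic acid (gallic acid, bought) | O=C(O)c1cc(O)c(O)c(O)c1
F5 | step 6 | tert-butyl 3,4,5-trihydroxybenzoate | CC(C)(C)OC(=O)c1cc(O)c(O)c(O)c1
F6 | step 6 | tert-butyl 4-(allyloxy)-3,5-dihydroxybenzoate | CC(C)(C)OC(=O)c1cc(O)c(OCC=C)c(O)c1
F7 | step 6 | tert-butyl 4-(allyloxy)-3,5-bis(benzyloxy)benzoate | CC(C)(C)OC(=O)c1cc(OCc2ccccc2)c(OCC=C)c(OCc2ccccc2)c1
F8 | step 6 | tert-butyl 3,5-bis(benzyloxy)-4-hydroxybenzoate | CC(C)(C)OC(=O)c1cc(OCc2ccccc2)c(O)c(OCc2ccccc2)c1
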